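**Plan**
- Retrosynthesis: remove the acetyl group and take C6–OH back to C6=O. Then remove H (C5) and Br (C1) and re-bond C1–C5. Ring A becomes the cyclopentane C1–C5 of a 1,5-cycloeudesman-6-one (cyclopropane C1/C5/C10, cyclohexanone C5–C10).
- Enabling feature: Br–C1 is γ to the C6 oxygen along C6–C5–C10–C1 and C5 carries H. This is the retron of a homoconjugate HBr addition to a cyclopropyl ketone. The C1–C5 bond is exocyclic to ring B and aligned with the C6 carbonyl.
- Further cuts: C1–C5 and C1–C10 (carbenoid C1 + alkene C5=C10), C1–C2 (CHI2 anion), C4–CH3 (Grignard), C4–C5 (vinyllithium + Weinreb amide). These lead back to (R)-piperitone (ring B, C7) and methyl 3-hydroxypropanoate (C2–C4).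
- Forward: ring B is bought and the C4–C1 chain is joined at C5. The cyclopentane and cyclopropane close together, then bromide expands the five-membered ring to the six-membered ring A.
- Stereochemistry: C7 comes from piperitone. The temporary 6α-OH is set by hydride attack anti to i-Pr, C4 by chelation to O6, and C1/C5/C10 by O6-directed carbenoid delivery. C1–Br is set by inversion, C5–H by α-protonation, and the final 6α-O by SmI2 (equatorial alcohol).

Key step: step 12

Assumption: eudesmane numbering (C1–C15) is used for all intermediates, α/β refer to the target drawn with the C10 methyl group β, and commercial (R)-(−)-piperitone is taken to be enantiopure.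

**Step 1**
Reactants: 1 methyl 3-hydroxypropanoate
Product: 2 methyl 3-[(tert-butyldimethylsilyl)oxy]propanoate
Conditions: TBSCl, imidazole, CH2Cl2, 0 °C to rt
Reagents that add atoms: tert-butyldimethylsilyl chloride, CC(C)(C)[Si](C)(C)Cl
Why: Standard silylation of a primary alcohol masks the future C2 oxygen against the organometallic steps.

**Step 2**
Reactants: 2 methyl 3-[(tert-butyldimethylsilyl)oxy]propanoate
Product: 3 3-[(tert-butyldimethylsilyl)oxy]-N-methoxy-N-methylpropanamide
Conditions: MeNH(OMe)·HCl, i-PrMgCl, THF, −20 °C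
Reagents that add atoms: N,O-dimethylhydroxylamine hydrochloride, CNOC.Cl
Why: Aminolysis of the ester by the magnesium amide (Weinreb amide synthesis) gives an acyl donor that stops at the ketone stage.

**Step 3**
Reactants: 4 (R)-(−)-piperitone
Product: 5 (6R)-2-iodo-3-methyl-6-(propan-2-yl)cyclohex-2-en-1-one
Conditions: I2, pyridine–CH2Cl2, 0 °C to rt, dark
Reagents that add atoms: iodine, II
Why: Pyridine-mediated α-iodination of an enone (Baylis–Hillman-type addition–iodination–elimination) places the handle at C5, and the weak base should leave C7 untouched.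

**Step 4**
Reactants: 5 (6R)-2-iodo-3-methyl-6-(propan-2-yl)cyclohex-2-en-1-one
Product: 6 (1S,6R)-2-iodo-3-methyl-6-(propan-2-yl)cyclohex-2-en-1-ol (OH and i-Pr cis)
Conditions: L-Selectride, THF, −78 °C; then H2O
Reagents that add atoms: none
Why: A bulky trialkylborohydride reduces β,β-disubstituted enones 1,2 and attacks equatorially, anti to the pseudoequatorial isopropyl group, which should give the pseudoaxial alcohol cis to i-Pr.

**Step 5**
Reactants: 6 (1S,6R)-2-iodo-3-methyl-6-(propan-2-yl)cyclohex-2-en-1-ol; 3 3-[(tert-butyldimethylsilyl)oxy]-N-methoxy-N-methylpropanamide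
Product: 8 3-[(tert-butyldimethylsilyl)oxy]-1-[(5R,6S)-6-hydroxy-2-methyl-5-(propan-2-yl)cyclohex-1-en-1-yl]propan-1-one, via dilithio species 7 (not isolated)
Conditions: t-BuLi (3.1 equiv), Et2O, −78 °C; then 3, −78 to −20 °C; H2O
Reagents that add atoms: tert-butyllithium, [Li]C(C)(C)C (lithium of 7 only)
Why: Deprotonation and iodine–lithium exchange give an alkoxide-vinyllithium that acylates once on the Weinreb amide (Weinreb ketone synthesis), forming C4–C5 without an O6 protecting group.

**Step 6**
Reactants: 8 hydroxy ketone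
Product: 9 (2R)-4-[(tert-butyldimethylsilyl)oxy]-2-[(5R,6S)-6-hydroxy-2-methyl-5-(propan-2-yl)cyclohex-1-en-1-yl]butan-2-ol
Conditions: MeMgBr (3.5 equiv), CH2Cl2–Et2O, −78 to −20 °C
Reagents that add atoms: methylmagnesium bromide, C[Mg]Br
Why: The magnesium alkoxide of O6 chelates the ketone oxygen, and the Grignard reagent attacks the carbonyl face turned towards H-6 and away from the vinylic methyl group (chelation-controlled Grignard addition), which should give the (R)-carbinol that becomes 4α-OH/4β-CH3.

**Step 7**
Reactants: 9 silyl ether diol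
Product: 10 (3R)-3-[(5R,6S)-6-hydroxy-2-methyl-5-(propan-2-yl)cyclohex-1-en-1-yl]butane-1,3-diol
Conditions: TBAF, THF, 0 °C to rt
Reagents that add atoms: none
Why: Fluoride cleaves the primary silyl ether under non-acidic conditions that spare the tertiary allylic alcohol.

**Step 8**
Reactants: 10 triol
Product: 11 (2R)-4-iodo-2-[(5R,6S)-6-hydroxy-2-methyl-5-(propan-2-yl)cyclohex-1-en-1-yl]butan-2-ol
Conditions: I2, PPh3, imidazole, THF, −10 °C
Reagents that add atoms: iodine, II
Why: The Appel-type iodination selects the unhindered primary alcohol over the hindered secondary and tertiary ones.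

**Step 9**
Reactants: 11 iodo diol
Product: 14 (2R)-5,5-diiodo-2-[(5R,6S)-6-hydroxy-2-methyl-5-(propan-2-yl)cyclohex-1-en-1-yl]pentan-2-ol, via bis-TMS iodide 12 (not isolated), via bis-TMS diiodide 13 (not isolated)
Conditions: (i) TMS-imidazole, CH2Cl2, rt, evaporate; (ii) CH2I2, LiHMDS, THF–Et2O, −78 °C, then 12, to rt, dark; (iii) K2CO3 (cat.), MeOH, 0 °C
Reagents that add atoms: diiodomethane, ICI; N-(trimethylsilyl)imidazole, C[Si](C)(C)n1ccnc1 (silyl groups of 12 and 13 only)
Why: SN2 alkylation of diiodomethyllithium by a primary iodide brings in C1 at the carbenoid oxidation level, and transient silylation prevents oxetane formation by the γ-alkoxide.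

**Step 10**
Reactants: 14 gem-diiodide diol
Product: 16 1,5-cycloeudesmane-4α,6α-diol (cyclopropane CH C1, 6-OH and 7-i-Pr on the α face of ring B; 10-CH3 and C4 on the β face; 4-OH on the side of C6), via zinc carbenoid 15 (not isolated)
Conditions: Et2Zn (4 equiv), CH2Cl2, −40 °C to rt, dark; then H2O
Reagents that add atoms: diethylzinc, CC[Zn]CC (zinc and ethyl groups of 15 only)
Why: Iodine–zinc exchange gives an α-iodoalkylzinc carbenoid that is held by the zinc alkoxide of the pseudoaxial 6α-oxygen and adds suprafacially to the α face of C5=C10 (intramolecular hydroxyl-directed Simmons–Smith reaction), closing the cyclopentane and cyclopropane and setting C1, C5 and C10 at once.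

**Step 11**
Reactants: 16 tricyclic diol
Product: 17 4α-hydroxy-1,5-cycloeudesman-6-one
Conditions: TPAP (cat.), NMO, 4 Å MS, CH2Cl2, rt
Reagents that add atoms: none
Why: The neutral Ley–Griffith oxidation touches only the secondary carbinol, raises C6 to the activating ketone level, and should not epimerise C7 or ionise the cyclopropylcarbinyl alcohols.

**Step 12**
Reactants: 17 4α-hydroxy-1,5-cycloeudesman-6-one
Product: 19 1β-bromo-4α-hydroxy-7α-isopropyl-5αH-eudesman-6-one, via aluminium enolate 18 (not isolated)
Conditions: Et2AlBr (2 equiv), CH2Cl2, −78 to −20 °C; then aq. Rochelle salt, −78 °C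
Reagents that add atoms: diethylaluminium bromide, CC[Al](Br)CC
Why: Et2AlBr first metallates the 4-OH (ethane) and the bromoaluminium alkoxide chelates the C6 carbonyl, so bromide attacks C1 from the rear of the C1–C5 bond and the electron pair flows into the C5=C6 aluminium enolate 18, which cuts the zero-atom bridge of the bicyclo[3.1.0]hexane and turns the cyclopentane C1–C2–C3–C4–C5 into the cyclohexane C1–C2–C3–C4–C5–C10. The closest known reaction types are the homoconjugate halide opening of cyclopropyl ketones by Et2AlI, TiCl4/R4NI or Me3SiX and the HBr opening of 3α,5-cyclo-6-keto steroids to 3β-bromo-6-ketones. No ring is closed in this step; release of the strain of the fused three- and five-membered rings drives it. C1 is set by SN2 inversion, which places Br β and equatorial because C1 lies on the α face of ring B opposite the 10β-methyl group, and C5 is set on quenching by protonation of the chelated enolate from the α face (the β face is closed by the 4β- and 10β-methyl groups) to give the trans-decalone, while C4, C7 and C10 are untouched. The step needs C1–C5 rather than C5–C10 cleavage: C1–C5 is exocyclic to the cyclohexanone ring and nearly parallel to the carbonyl π orbitals whereas C5–C10 is endocyclic and lies near their nodal plane, and C1 is a secondary carbon open to rear-side attack whereas C10 is fully substituted. Keeping O4 as an aluminium alkoxide (a poor leaving group) and working cold without Brønsted acid is meant to prevent loss of the β-oxygen, retro-aldol cleavage and epimerisation at C7.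

**Step 13**
Reactants: 19 bromo ketol
Product: 20 austradiol, 1β-bromo-7α-isopropyl-5αH-eudesmane-4α,6α-diol
Conditions: SmI2 (2.5 equiv), THF–H2O, 0 °C
Reagents that add atoms: none
Why: Ketyl reduction with SmI2–H2O, with samarium held between O6 and the 4α-oxygen, protonates C6 from the hindered β face and should give the equatorial 6α-alcohol that α-face hydride attack would not give, while an unactivated secondary bromide is reduced much more slowly than a ketone without HMPA or amine.

**Step 14**
Reactants: 20 austradiol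
Product: 21 austradiol acetate
Conditions: Ac2O, pyridine, DMAP (cat.), CH2Cl2, rt
Reagents that add atoms: acetic anhydride, CC(=O)OC(C)=O
Why: DMAP-catalysed acetylation takes the secondary equatorial alcohol and leaves the tertiary 4-OH free.

**Compound list**

| No. | Name | SMILES | Role |
|---|---|---|---|
| 1 | methyl 3-hydroxypropanoate | COC(=O)CCO | starting material |
| 2 | methyl 3-[(tert-butyldimethylsilyl)oxy]propanoate | COC(=O)CCO[Si](C)(C)C(C)(C)C | intermediate |
| 3 | 3-[(tert-butyldimethylsilyl)oxy]-N-methoxy-N-methylpropanamide | CON(C)C(=O)CCO[Si](C)(C)C(C)(C)C | intermediate |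
| 4 | (R)-(−)-piperitone | O=C1[C@@H](C(C)C)CCC(C)=C1 | starting material |
| 5 | (6R)-2-iodo-3-methyl-6-(propan-2-yl)cyclohex-2-en-1-one | O=C1[C@@H](C(C)C)CCC(C)=C1I | intermediate |
| 6 | (1S,6R)-2-iodo-3-methyl-6-(propan-2-yl)cyclohex-2-en-1-ol | O[C@H]1[C@@H](C(C)C)CCC(C)=C1I | intermediate |
| 7 | dilithio species (lithium alkoxide and vinyllithium from 6) | [Li]O[C@H]1[C@@H](C(C)C)CCC(C)=C1[Li] | intermediate |
| 8 | 3-[(tert-butyldimethylsilyl)oxy]-1-[(5R,6S)-6-hydroxy-2-methyl-5-(propan-2-yl)cyclohex-1-en-1-yl]propan-1-one | O[C@H]1[C@@H](C(C)C)CCC(C)=C1C(=O)CCO[Si](C)(C)C(C)(C)C | intermediate |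
| 9 | (2R)-4-[(tert-butyldimethylsilyl)oxy]-2-[(5R,6S)-6-hydroxy-2-methyl-5-(propan-2-yl)cyclohex-1-en-1-yl]butan-2-ol | O[C@H]1[C@@H](C(C)C)CCC(C)=C1[C@](C)(O)CCO[Si](C)(C)C(C)(C)C | intermediate |
| 10 | (3R)-3-[(5R,6S)-6-hydroxy-2-methyl-5-(propan-2-yl)cyclohex-1-en-1-yl]butane-1,3-diol | O[C@H]1[C@@H](C(C)C)CCC(C)=C1[C@](C)(O)CCO | intermediate |
| 11 | (2R)-4-iodo-2-[(5R,6S)-6-hydroxy-2-methyl-5-(propan-2-yl)cyclohex-1-en-1-yl]butan-2-ol | O[C@H]1[C@@H](C(C)C)CCC(C)=C1[C@](C)(O)CCI | intermediate |
| 12 | bis(trimethylsilyl) ether of 11 | C[Si](C)(C)O[C@H]1[C@@H](C(C)C)CCC(C)=C1[C@](C)(O[Si](C)(C)C)CCI | intermediate |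
| 13 | bis(trimethylsilyl) ether of 14 | C[Si](C)(C)O[C@H]1[C@@H](C(C)C)CCC(C)=C1[C@](C)(O[Si](C)(C)C)CCC(I)I | intermediate |
| 14 | (2R)-5,5-diiodo-2-[(5R,6S)-6-hydroxy-2-methyl-5-(propan-2-yl)cyclohex-1-en-1-yl]pentan-2-ol | O[C@H]1[C@@H](C(C)C)CCC(C)=C1[C@](C)(O)CCC(I)I | intermediate |
| 15 | zinc carbenoid (bis(ethylzinc) alkoxide, C1 as CH(I)ZnEt) | CC[Zn]O[C@H]1[C@@H](C(C)C)CCC(C)=C1[C@](C)(O[Zn]CC)CCC(I)[Zn]CC | intermediate |
| 16 | 1,5-cycloeudesmane-4α,6α-diol (7α-i-Pr, 10β-CH3) | O[C@H]1[C@@H](C(C)C)CC[C@@]2(C)[C@@H]3CC[C@@](C)(O)[C@]123 | intermediate |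
| 17 | 4α-hydroxy-1,5-cycloeudesman-6-one | O=C1[C@@H](C(C)C)CC[C@@]2(C)[C@@H]3CC[C@@](C)(O)[C@]123 | intermediate |
| 18 | cyclic ethylaluminium 4-alkoxide/Δ5-6-enolate of 19 | CC[Al]1OC2=C3[C@](C)(O1)CC[C@@H](Br)[C@]3(C)CC[C@@H]2C(C)C | intermediate |
| 19 | 1β-bromo-4α-hydroxy-7α-isopropyl-5αH-eudesman-6-one | O=C1[C@@H](C(C)C)CC[C@@]2(C)[C@H](Br)CC[C@@](C)(O)[C@H]12 | intermediate |
| 20 | austradiol (1β-bromo-4α,6α-diol) | O[C@H]1[C@@H](C(C)C)CC[C@@]2(C)[C@H](Br)CC[C@@](C)(O)[C@H]12 | intermediate |
| 21 | austradiol acetate | CC(=O)O[C@H]1[C@@H](C(C)C)CC[C@@]2(C)[C@H](Br)CC[C@@](C)(O)[C@H]12 | target |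

**Step count:** 14 steps in total. The longest linear sequence is 12 steps (steps 3–14 from 4).

**Steps most likely to fail**

1. **Step 10.**
   - The alkene is tetrasubstituted and α attack brings the methyl groups C14 and C15 together. The carbenoid may therefore decay by 1,2-hydride shift, add to the β face, or leave time for zinc iodide to ionise the tertiary allylic alkoxide.
   - The fallback sets out from 14 and comes back at 17, so step 11 is skipped.
   - MnO2 in CH2Cl2 oxidises the allylic 6-OH to the enone gem-diiodide F1.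
   - Visible-light photoredox reduction (Ru(bpy)3(PF6)2 cat., i-Pr2NEt, MeCN) then forms the α-iodoalkyl radical. This radical adds to the enone β-carbon C10 along the axial trajectory cis to the isopropyl group.
   - The C5 α-keto radical or enolate closes the three-membered ring on C1 with loss of iodide (radical–polar crossover cyclopropanation). No directing group is needed.

2. **Step 12.**
   - Bromide may attack C10 with C5–C10 cleavage, giving a hydroazulene skeleton. The aldolate may open by retro-aldol reaction or lose the C4 oxygen, and C7 may epimerise.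
   - The fallback sets out from 16 and comes back at 20, bypassing 17 and 19. It uses the cationic cyclopropylcarbinyl–homoallyl (i-steroid type) rearrangement.
   - Ms2O/Et3N in CH2Cl2 at −40 °C gives the 6-mesylate F2.
   - LiBr in THF converts F2 into 1β-bromo-7α-isopropyleudesm-5-en-4α-ol F3.
   - mCPBA/NaHCO3 gives the 5α,6α-epoxide F4 (the β face is shielded by two methyl groups, and the 4α-OH can hydrogen-bond to the peracid).
   - Cp2TiCl (Cp2TiCl2, Mn) with 1,4-cyclohexadiene opens the 2,3-epoxy alcohol through the tertiary C5 radical to the 1,3-diol 20.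

3. **Step 6.**
   - Facial selectivity may be poor or reversed. The ketone may also be enolised, with β-elimination of silanolate.
   - The fallback sets out from 6 (through 7) and comes back at 10. It exchanges the roles of the two carbon groups on the same chelate.
   - Species 7 is acylated with N-methoxy-N-methylacetamide to the methyl ketone F5.
   - Vinylmagnesium bromide adds to give the vinyl carbinol F6. With an unchanged facial preference this inverts the outcome at C4, and there is no β-leaving group.
   - 9-BBN followed by NaBO3 hydroborates the monosubstituted alkene to give triol 10.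

**Further compounds**
F1 | step 10 | (6R)-2-[(2R)-2-hydroxy-5,5-diiodopentan-2-yl]-3-methyl-6-(propan-2-yl)cyclohex-2-en-1-one | O=C1[C@@H](C(C)C)CCC(C)=C1[C@](C)(O)CCC(I)I
F2 | step 12 | 4α-hydroxy-1,5-cycloeudesman-6α-yl methanesulfonate | CS(=O)(=O)O[C@H]1[C@@H](C(C)C)CC[C@@]2(C)[C@@H]3CC[C@@](C)(O)[C@]123
F3 | step 12 | 1β-bromo-7α-isopropyleudesm-5-en-4α-ol | C1=C2[C@](C)(O)CC[C@@H](Br)[C@]2(C)CC[C@@H]1C(C)C
F4 | step 12 | 1β-bromo-5α,6α-epoxy-7α-isopropyleudesman-4α-ol | O1[C@H]2[C@@H](C(C)C)CC[C@@]3(C)[C@H](Br)CC[C@@](C)(O)[C@]123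
F5 | step 6 | 1-[(5R,6S)-6-hydroxy-2-methyl-5-(propan-2-yl)cyclohex-1-en-1-yl]ethan-1-one | O[C@H]1[C@@H](C(C)C)CCC(C)=C1C(C)=O
F6 | step 6 | (2R)-2-[(5R,6S)-6-hydroxy-2-methyl-5-(propan-2-yl)cyclohex-1-en-1-yl]but-3-en-2-ol | O[C@H]1[C@@H](C(C)C)CCC(C)=C1[C@](C)(O)C=C
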